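All runs are simulated with made-up constants; the scatter is artificial.

Take the gap between G and its plateau as the clock of this flask, and count in its half-lives how far the hour lies past the crossing from kinetic to thermodynamic control.

| flask | E | remark | time |
|---|---|---|---|
| Saturday's | 0.010 M | the very flask that is asked about, followed so far |  |
| Tuesday's | 0.0067 M | run made earlier |  |
| flask | 0.010 M |  | 1.0 h |

- Saturday's (time / min: E / %, G / %): 1.33: 56.2, 7.9; 4.00: 23.6, 12.6; 6.00: 16.6, 14.6; 10.0: 12.6, 15.6; 15.0: 11.7, 17.0; 20.0: 11.7, 18.1
- Tuesday's (time / min: E / %, G / %): 5.00: 19.7, 13.3; 8.00: 14.7, 15.1; 12.0: 12.3, 16.4; 20.0: 11.3, 18.2; 40.0: 11.2, 18.3; 60.0: 11.8, 19.7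

(readings scatter by 0.3 percentage points)

1. how much of the E has reacted by 1.0 h
2. how much G there is at 1.0 h, in percent of the E charged
3. how much Q there is at 1.0 h, in percent of the E charged
4. amount of G if the flask were left three thousand times as long, in percent of the E charged

The percentages of the two runs matched at their different charges, with G at 18.1% and 18.2% after 20.0 min, so I carried Tuesday's gaps over to Saturday's flask. On the fastest rung, E in Saturday's run fell towards its plateau with a half-life that I read as 1.40 min. On the next rung I set G's plateau at 19.0%, the mean of Tuesday's last two readings, though these lay 1.4 percentage points apart against a scatter of 0.3 points. Tuesday's gap shrank from 5.7 points at 5.00 min to 2.6 points at 12.0 min, which gave 6.18 min for t_G, the settling half-life, the time in which G's gap to its plateau halves. This rung is slower than E's, so in Saturday's run E had flattened at 11.7% by 15.0 min while G still climbed. On the last rung, the hour lay 7.77 half-lives past Tuesday's 12.0 min reading, which by my reckoning left a gap of 0.012 points. I took a late E of 11.5% from Tuesday's last two readings, and I therefore committed to 88.5% of E reacted and to G at 19.0%, which I also kept for the long wait, having no rate for it. Q by difference came to 69.5%, shared with whatever I could not read.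

The forecast gave 88.4% reacted, G 19.1%, Q 69.3% and G 20% on the long wait, “assuming no other species”.

The flask gave 88.7% reacted, G 19.2%, Q 55.8%, and G 15.9% on the long wait.

    E ⇌ L (K = 0.460, k = 0.0784 min⁻¹)
    2 E → J (k = 0.00453 M⁻¹ min⁻¹)
    G ⇌ D (K = 0.438, k = 0.0930 min⁻¹)
    D ⇌ Q (K = 6.62, k = 0.249 min⁻¹)
    E ⇌ G (K = 1.70, k = 0.0783 min⁻¹)
    Q ⇌ E (k = 0.0609 min⁻¹)

G and D relaxed with a half-life of 2.27 min, and D and Q with 2.42 min, both short against the hour; at that hour D stood at 8.42% and L at 5.21%, and Q, D and L together came to 69.4% against my 69.5%. My t_G of 6.18 min left G at 19.0% at the hour, where the flask held 19.2%, and from Tuesday's gap it put G at 17.1% in the neighbour flask read at 15 min, which held 17.3%.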